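Assumptions: compounds 1, 5 and 9 are taken as purchased, as is the tetramethoxyacetophenone used only in the fallback to step 5. Compound 10 has one stereocenter, which disappears on aromatization, so it is made and used as the racemate. Atoms are numbered as in the flavone throughout (O1, C2 to C8a, ring B primed), also in open-chain precursors.

## Analysis of the target

The target is a flavone: a chromen-4-one (rings A and C) with an aryl group (ring B) at C2. It has no stereocenter, so the whole problem is one of regiochemistry. Ring B is an isovanillyl unit (3'-OH, 4'-OCH3) that can be bought complete, and ring C is an ordinary γ-pyrone. The difficulty sits in ring A, which is fully substituted: C5, C6, C7 and C8 all carry oxygen, two as free phenols (C5, C6) and two as methyl ethers (C7, C8). Four neighbouring oxygens must therefore be placed and then told apart, and the usual chelation handle of a flavone singles out only O5. The sensitive parts are the 5,6-dihydroxy unit, which is easily oxidized to a quinone in base and air, the free phenols in general, and the pyranone, which hard nucleophiles can open by conjugate addition. The strategy reads C5 to C8 as an oxidized polyketide chain: C5 is an ester carbon on C4a, and C8–C7–C6 is a chain CH(OCH3)–CO–CH2(OR) on C8a. One C5–C6 bond then closes ring A with every oxygen already in place and already carrying its own label (H, methyl or benzyl).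

## Retrosynthetic reasoning

**13 from 12.** The two O–benzyl bonds at O6 and O3' are cut last. Benzyl is the one label that falls under neutral reductive conditions and leaves the methyl ethers alone. Keeping O6 masked until the end means the oxidation-prone 5,6-dihydroxy unit exists only in the final product.

**12 from 11.** The O7–CH3 bond is cut. In 11 the only free phenols are at C5 and C7. The 5-OH is tied to the C4 carbonyl by a hydrogen bond, while the 7-OH is the acidic end of a vinylogous acid. A single methylation should therefore go to O7. This is why the ring-forming step is arranged to deliver O7 as a free hydroxyl (from a ketone) and O6 as a benzyl ether (from the enolate carbon).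

**11 from 10 (key disconnection).** The C5–C6 bond of ring A is cut. C5 becomes the carbon of a methyl ester on C4a, and C6 becomes the α-methylene of a ketone whose carbonyl is C7. Ring C and ring B stay intact in pyranone 10. This cut gives both ends their natural polarity: acyl acceptor at the carboxyl oxidation level of C5, enolate donor at C6. It leaves no oxygen to be introduced on an arene afterwards. The forward reaction must be a base-mediated intramolecular Claisen condensation followed by two enolizations, which turn the new cyclohexenedione into the 5,7-dihydroxybenzene ring.

**10 from 8 and 9.** The C7–C8 bond is cut. The methylene of the methoxymethyl group in 8 is γ to both the ring carbonyl and the ester through the C8a=C4a bond, and it is the only acidic position of 8. Its dienolate can be acylated with acid chloride 9, which brings in C7 and C6 together with the benzyloxy group. The gain is that the whole ring-A chain is assembled from two purchased two-carbon pieces, each carrying its oxygen.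

**8 from 4 and 5.** Ring C is cut at O1–C8a and C4–C4a. β-Keto ester 5 supplies C8 (with its methoxy group), C8a, C4a and the ester carbon C5. Acid 4 supplies C4, C3, C2 and ring B. In the forward direction, the magnesium enolate of 5 is C-acylated by acid chloride 6 to the tricarbonyl compound 7, and the enol oxygen of the methoxyacetyl group adds to the ynone to close the pyranone. An alternative path through an open-chain aroyl diketo ester was set aside: such an ester has two acidic methylene groups that compete in the acylation, and it can lactonize to a hydroxy-2-pyranone. Compound 5 has one doubly activated carbon, and the ynone cannot lactonize.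

**4 from 2 from 1.** The alkyne–carboxyl bond and the triple bond are traced back to the formyl group of aldehyde 1 by one-carbon homologation to dibromoalkene 2, rearrangement to acetylide 3 and carboxylation. Ring B, with the 3'-oxygen benzylated and the 4'-oxygen methylated, is bought in 1 and never touched again until the last step.

## Alternatives that were turned down

**Alternative 1: formyl C–H acylation with a sulfoxonium ylide.**
- Disconnection: ring C is cut at C3–C4 and O1–C2. This gives a fully substituted salicylaldehyde A2 (ring A complete, O5 and O6 tied as a diphenylmethylene ketal) and the aroyl sulfoxonium ylide A3 (ring B with C2 and C3).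
- Forward key step: with [Cp*RhCl2]2 (trivalent rhodium) the phenol directs activation of the formyl C–H bond. The acyl–rhodium species takes up the ylide as a carbene equivalent and forms C3–C4. The phenol then condenses on the aroyl carbonyl to give flavone A1.
- For it: the step is convergent and is an established way to chromones. The ketal marks O5 and O6 clearly against the two methyl ethers.
- Against it: A2 is a hexasubstituted benzene with four contiguous oxygens in three different states. Making it is the actual synthesis, so the difficulty is moved into the starting material, not solved. The formyl group of A2 also has two ortho substituents, and the acid set free in the cyclodehydration endangers the ketal.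
- Comparison: on convergence and on precedent for the key step this alternative is stronger. The chosen route offers instead a ring A made from purchased acyclic pieces, with no substitution chemistry on a crowded arene.

**Alternative 2: late double methoxylation of a dibromoflavone.**
- Disconnection: no skeletal bond is cut. The skeleton of the natural flavone A6 is kept, and the C6–O and C8–O bonds are traced back to C–Br bonds in dibromide A5.
- Forward key step: NaOCH3 with CuBr (monovalent copper) in dimethylformamide replaces both bromides in an Ullmann-type substitution and gives A4. No ring is formed.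
- For it: this is the shortest plan. The skeleton is certain, and bromination of a 5,7-dioxygenated ring A goes to C6 and C8 by itself. On step count and on starting material it is clearly ahead of the chosen route.
- Against it: both substitutions take place at carbons flanked by two oxygen substituents, next to a free chelating 5-OH, where reduction of the C–Br bond competes. More seriously, A4 carries OCH3 at C6, the same label as at C7, C8 and C4'. The target needs a free 6-OH, so the end of the route depends on cleaving one particular methyl ether out of four, with only the neighbouring 5-OH to direct it.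
- Comparison: the chosen route brings O6 in as a benzyl ether from the start, so its release is unambiguous.

**Alternative 3: Diels–Alder benzannulation.**
- Disconnection: ring A is cut at C6–C7 and C8–C8a. This gives diene A8 (a pyranone whose C8a=C4a bond and a silyloxy-benzyloxy-vinyl group at C4a form the diene) and the dichloro dienophile A9.
- Forward key step: a [4+2] cycloaddition followed by loss of two molecules of HCl gives A7.
- For it: two C–C bonds and ring A are made in one step. The oxygens carry orthogonal labels (silyl at O5, benzyl at O6, a carbonate across O7 and O8), and aromatization is a strong driving force. On bonds formed per step it is stronger than the chosen route.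
- Against it: the diene has to use the C8a=C4a bond of a 4-pyranone, which is acceptor-polarized and part of a stabilized cross-conjugated ring, so the cycloaddition costs that stabilization. A9 is a tetrasubstituted alkene with two donor oxygens and is a sluggish dienophile that calls for forcing conditions. The silyl enol ether of A8 must survive those conditions and the HCl set free. After the key step, four further operations remain (desilylation, carbonate cleavage, double methylation, debenzylation).
- Comparison: the chosen route forms only one C–C bond in its key step, but from a precursor whose donor and acceptor are matched, and it needs only two steps afterwards.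

Key step: step 5

## Route

Step 1
Reactants: 1 3-(benzyloxy)-4-methoxybenzaldehyde
Product: 2 2-(benzyloxy)-4-(2,2-dibromoethenyl)-1-methoxybenzene
Conditions: CBr4, PPh3, CH2Cl2, 0 °C
Reagents that add atoms: carbon tetrabromide, BrC(Br)(Br)Br
Why: Corey–Fuchs dibromoolefination, a Wittig reaction of the ylide Ph3P=CBr2 with an unhindered aryl aldehyde; the benzyl and methyl ethers are inert.

Step 2
Reactants: 2 2-(benzyloxy)-4-(2,2-dibromoethenyl)-1-methoxybenzene
Product: 4 3-[3-(benzyloxy)-4-methoxyphenyl]prop-2-ynoic acid, via lithium arylacetylide 3 (not isolated)
Conditions: n-BuLi (2.2 equiv), THF, −78 °C; CO2, −78 °C to rt; aq HCl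
Reagents that add atoms: carbon dioxide, O=C=O
Why: Second stage of the Corey–Fuchs sequence: bromine–lithium exchange, loss of LiBr with 1,2-shift (Fritsch–Buttenberg–Wiechell rearrangement) and deprotonation give the acetylide, which is carboxylated; at −78 °C the benzyl ether should not be metalated.

Step 3
Reactants: 4 3-[3-(benzyloxy)-4-methoxyphenyl]prop-2-ynoic acid; 5 methyl 4-methoxy-3-oxobutanoate
Product: 8 methyl 6-[3-(benzyloxy)-4-methoxyphenyl]-2-(methoxymethyl)-4-oxo-4H-pyran-3-carboxylate, via arylpropynoyl chloride 6 (not isolated), via C-acylated ynone keto ester 7 (not isolated)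
Conditions: (COCl)2, cat. DMF, CH2Cl2, 0 °C to rt, evaporate; 5, MgCl2, pyridine, CH2Cl2, 0 °C to rt; Et3N, rt
Reagents that add atoms: none
Why: Acid chloride formation, then magnesium-chelate-controlled C-acylation of the β-keto ester at its single doubly activated carbon, then 6-endo-dig oxa-Michael addition of the methoxyacetyl enol oxygen to the ynone; formation of γ-pyrone-3-carboxylates from arylpropynoyl chlorides and β-keto ester enolates is a long-known reaction type, and any HCl adduct of 6 should converge on the same ring by addition–elimination.

Step 4
Reactants: 8 methyl 6-[3-(benzyloxy)-4-methoxyphenyl]-2-(methoxymethyl)-4-oxo-4H-pyran-3-carboxylate; 9 (benzyloxy)acetyl chloride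
Product: 10 racemic methyl 6-[3-(benzyloxy)-4-methoxyphenyl]-2-[3-(benzyloxy)-1-methoxy-2-oxopropyl]-4-oxo-4H-pyran-3-carboxylate
Conditions: LiN(SiMe3)2 (2.2 equiv), THF, −78 °C; 9, −78 °C; AcOH, −78 °C to rt
Reagents that add atoms: none
Why: Vinylogous Claisen-type acylation: the methylene of the methoxymethyl group is γ to both the ring carbonyl and the ester and is the only acidic site, and its lithium dienolate should react at the exocyclic carbon because only that restores the pyranone. The second equivalent of base deprotonates the more acidic product and so suppresses proton transfer and double acylation; a ketene formed from 9 would give the same product enolate. The new stereocenter is formed without control and is lost in step 5.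

Step 5
Reactants: 10 racemic methyl 6-[3-(benzyloxy)-4-methoxyphenyl]-2-[3-(benzyloxy)-1-methoxy-2-oxopropyl]-4-oxo-4H-pyran-3-carboxylate
Product: 11 6,3'-bis(benzyloxy)-5,7-dihydroxy-8,4'-dimethoxyflavone
Conditions: NaOCH3 (4 equiv), CH3OH–THF, argon, 0 to 50 °C; aq HCl
Reagents that add atoms: none
Why: Proposed new method: methoxide first removes the most acidic proton, C8–H, reversibly and without consequence; in equilibrium the ketone also enolizes toward C6, this enolate carbon adds to the ester carbonyl C5 on the neighbouring ring carbon, the tetrahedral intermediate loses methoxide, and the cyclohexenedione so formed tautomerizes at C6 and C8 to the 5,7-dihydroxybenzene ring, held as its phenoxide. The closest known reaction types are the Dieckmann-type cyclization of 2-(2-oxoalkyl)benzoates to 1,3-naphthalenediols and the Claisen folding of poly-β-carbonyl chains to phloroglucinols; here the benzoate is replaced by a 4-pyranone-3-carboxylate, whose C8a=C4a bond holds donor chain and acceptor ester cis and within reach. Ring A closes in the 6-(enolendo)-exo-trig mode, which is favoured for enolates. No stereocenter is formed, and the one in 10 disappears. The selectivity needed is C-acylation through C6 over O-acylation by the C7 enolate oxygen, which would close a fused enol lactone. In methanolic methoxide that lactone should be reopened to 10, ester exchange is degenerate and conjugate addition of methoxide to the pyranone is reversible, whereas only the C–C closure leads to an aromatic phenoxide and is therefore the irreversible exit. The C8-deprotonated resting form also shields the C7 ketone against retro-Claisen attack.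

Step 6
Reactants: 11 6,3'-bis(benzyloxy)-5,7-dihydroxy-8,4'-dimethoxyflavone
Product: 12 6,3'-bis(benzyloxy)-5-hydroxy-7,8,4'-trimethoxyflavone
Conditions: CH3I (1.2 equiv), K2CO3 (1.2 equiv), acetone, rt
Reagents that add atoms: iodomethane, CI
Why: Williamson etherification under chelation control: the 7-OH is the acidic end of a vinylogous acid, whereas the 5-OH is locked in a hydrogen bond to the C4 carbonyl, so one equivalent of weak base and a small electrophile should alkylate O7 only.

Step 7
Reactants: 12 6,3'-bis(benzyloxy)-5-hydroxy-7,8,4'-trimethoxyflavone
Product: 13 5,6,3'-trihydroxy-7,8,4'-trimethoxyflavone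
Conditions: H2 (1 atm), Pd/C, EtOAc–CH3OH, rt; work-up under argon
Reagents that add atoms: none
Why: Catalytic hydrogenolysis of both aryl benzyl ethers; the methyl ethers and the conjugated C2=C3 bond of the flavone should be untouched at 1 atm if the reaction is stopped after uptake of two equivalents, and exclusion of air protects the 5,6-dihydroxy unit.

## Compound list

1 | 3-(benzyloxy)-4-methoxybenzaldehyde | COc1ccc(C=O)cc1OCc1ccccc1 | starting material
2 | 2-(benzyloxy)-4-(2,2-dibromoethenyl)-1-methoxybenzene | COc1ccc(C=C(Br)Br)cc1OCc1ccccc1 | intermediate
3 | lithium [3-(benzyloxy)-4-methoxyphenyl]acetylide | [Li]C#Cc1ccc(OC)c(OCc2ccccc2)c1 | intermediate (not isolated)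
4 | 3-[3-(benzyloxy)-4-methoxyphenyl]prop-2-ynoic acid | COc1ccc(C#CC(=O)O)cc1OCc1ccccc1 | intermediate
5 | methyl 4-methoxy-3-oxobutanoate | COCC(=O)CC(=O)OC | starting material
6 | 3-[3-(benzyloxy)-4-methoxyphenyl]prop-2-ynoyl chloride | COc1ccc(C#CC(=O)Cl)cc1OCc1ccccc1 | intermediate (not isolated)
7 | methyl 5-[3-(benzyloxy)-4-methoxyphenyl]-2-(methoxyacetyl)-3-oxopent-4-ynoate | COCC(=O)C(C(=O)OC)C(=O)C#Cc1ccc(OC)c(OCc2ccccc2)c1 | intermediate (not isolated)
8 | methyl 6-[3-(benzyloxy)-4-methoxyphenyl]-2-(methoxymethyl)-4-oxo-4H-pyran-3-carboxylate | COCc1oc(-c2ccc(OC)c(OCc3ccccc3)c2)cc(=O)c1C(=O)OC | intermediate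
9 | (benzyloxy)acetyl chloride | O=C(Cl)COCc1ccccc1 | starting material
10 | racemic methyl 6-[3-(benzyloxy)-4-methoxyphenyl]-2-[3-(benzyloxy)-1-methoxy-2-oxopropyl]-4-oxo-4H-pyran-3-carboxylate | COC(=O)c1c(C(OC)C(=O)COCc2ccccc2)oc(-c2ccc(OC)c(OCc3ccccc3)c2)cc1=O | intermediate
11 | 6,3'-bis(benzyloxy)-5,7-dihydroxy-8,4'-dimethoxyflavone | COc1ccc(-c2cc(=O)c3c(O)c(OCc4ccccc4)c(O)c(OC)c3o2)cc1OCc1ccccc1 | intermediate
12 | 6,3'-bis(benzyloxy)-5-hydroxy-7,8,4'-trimethoxyflavone | COc1ccc(-c2cc(=O)c3c(O)c(OCc4ccccc4)c(OC)c(OC)c3o2)cc1OCc1ccccc1 | intermediate
13 | 5,6,3'-trihydroxy-7,8,4'-trimethoxyflavone | COc1ccc(-c2cc(=O)c3c(O)c(O)c(OC)c(OC)c3o2)cc1O | target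

## Step count and risk

Total step count: 7. Longest linear sequence: 7 steps (1 to 13). Compounds 5 and 9 are bought and enter in steps 3 and 4.

**Step 5 (key step, proposed new method).**
- What may go wrong: the closure may be too slow. The substrate rests as the C8-deprotonated, delocalized anion, and the ester is a push–pull ester that the ring oxygen makes poorly electrophilic. While the substrate waits, two destructive processes can take over: retro-Claisen cleavage of the C7–C8 bond by methoxide, and conjugate opening of the pyranone. O-acylation to the enol lactone may also hold the material back if its reopening is slow.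
- Fallback (known chemistry; ring A is bought and not built): the route sets out again from aldehyde 1. Claisen–Schmidt condensation with 1-(2-hydroxy-3,4,5,6-tetramethoxyphenyl)ethanone F1 (KOH, ethanol) should give the chalcone (E)-3-[3-(benzyloxy)-4-methoxyphenyl]-1-(2-hydroxy-3,4,5,6-tetramethoxyphenyl)prop-2-en-1-one F2. Oxidative cyclization with catalytic I2 in hot dimethyl sulfoxide should close ring C to 3'-benzyloxy-5,6,7,8,4'-pentamethoxyflavone F3. AlBr3 in acetonitrile is expected to cleave the 5-methoxy group through the carbonyl chelate and then the neighbouring 6-methoxy group, giving 3'-benzyloxy-5,6-dihydroxy-7,8,4'-trimethoxyflavone F4. Hydrogenolysis as in step 7 then returns to the route at 13. The price is a selective demethylation, which the main route avoids.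

**Step 3.**
- What may go wrong: nucleophiles (chloride, pyridine, the enolate) may add to the triple bond of the acid chloride in competition with C-acylation. The tricarbonyl intermediate may also lose its methoxyacetyl group before ring closure.
- Fallback (the order of the two acylations is reversed and no ynoyl chloride is made): starting from acid 4, activation with 1,1'-carbonyldiimidazole and decarboxylative Claisen condensation with the magnesium salt of monomethyl malonate should give methyl 5-[3-(benzyloxy)-4-methoxyphenyl]-3-oxopent-4-ynoate F5. Its single active methylene is C-acylated with methoxyacetyl chloride (MgCl2, pyridine) to give 7, which closes to 8 and rejoins the route there.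

**Step 4.**
- What may go wrong: the dienolate may be acylated on oxygen in competition with carbon, and the amide base may consume the acid chloride.
- Fallback (aldol addition and oxidation in place of acylation): starting from 8, the lithium dienolate is added to benzyloxyacetaldehyde at −78 °C and quenched cold with acetic acid. This should give methyl 6-[3-(benzyloxy)-4-methoxyphenyl]-2-[3-(benzyloxy)-2-hydroxy-1-methoxypropyl]-4-oxo-4H-pyran-3-carboxylate F6 as a mixture of racemic diastereomers. It is oxidized at once with Dess–Martin periodinane, before the hydroxyl group can lactonize onto the neighbouring ester, and the route is rejoined at 10.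

**Step 6.**
- What may go wrong: alkylation of O7, which is flanked on both sides, may be slow, and methylation of O5 may set in once more base or heat is applied.
- Fallback (exhaustive alkylation and chelation-controlled dealkylation in place of selective alkylation): starting from 11, excess dimethyl sulfate and K2CO3 in refluxing acetone should give 6,3'-bis(benzyloxy)-5,7,8,4'-tetramethoxyflavone F7. BCl3 with pentamethylbenzene in CH2Cl2 at −78 °C is then expected to cleave the chelated 5-methoxy group and both benzyl ethers. This returns to the route at 13 and bypasses 12 and step 7.

## Further compounds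

F1 | step 5 | 1-(2-hydroxy-3,4,5,6-tetramethoxyphenyl)ethanone | CC(=O)c1c(O)c(OC)c(OC)c(OC)c1OC
F2 | step 5 | (E)-3-[3-(benzyloxy)-4-methoxyphenyl]-1-(2-hydroxy-3,4,5,6-tetramethoxyphenyl)prop-2-en-1-one | COc1ccc(/C=C/C(=O)c2c(O)c(OC)c(OC)c(OC)c2OC)cc1OCc1ccccc1
F3 | step 5 | 3'-benzyloxy-5,6,7,8,4'-pentamethoxyflavone | COc1ccc(-c2cc(=O)c3c(OC)c(OC)c(OC)c(OC)c3o2)cc1OCc1ccccc1
F4 | step 5 | 3'-benzyloxy-5,6-dihydroxy-7,8,4'-trimethoxyflavone | COc1ccc(-c2cc(=O)c3c(O)c(O)c(OC)c(OC)c3o2)cc1OCc1ccccc1
F5 | step 3 | methyl 5-[3-(benzyloxy)-4-methoxyphenyl]-3-oxopent-4-ynoate | COC(=O)CC(=O)C#Cc1ccc(OC)c(OCc2ccccc2)c1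
F6 | step 4 | methyl 6-[3-(benzyloxy)-4-methoxyphenyl]-2-[3-(benzyloxy)-2-hydroxy-1-methoxypropyl]-4-oxo-4H-pyran-3-carboxylate (mixture of racemic diastereomers) | COC(=O)c1c(C(OC)C(O)COCc2ccccc2)oc(-c2ccc(OC)c(OCc3ccccc3)c2)cc1=O
F7 | step 6 | 6,3'-bis(benzyloxy)-5,7,8,4'-tetramethoxyflavone | COc1ccc(-c2cc(=O)c3c(OC)c(OCc4ccccc4)c(OC)c(OC)c3o2)cc1OCc1ccccc1
A1 | alternative 1 | 3'-benzyloxy-7,8,4'-trimethoxy-5,6-(diphenylmethylenedioxy)flavone | COc1ccc(-c2cc(=O)c3c4OC(c5ccccc5)(c5ccccc5)Oc4c(OC)c(OC)c3o2)cc1OCc1ccccc1
A2 | alternative 1 | 5-hydroxy-6,7-dimethoxy-2,2-diphenyl-1,3-benzodioxole-4-carbaldehyde | O=Cc1c(O)c(OC)c(OC)c2OC(c3ccccc3)(c3ccccc3)Oc12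
A3 | alternative 1 | 1-[3-(benzyloxy)-4-methoxyphenyl]-2-[dimethyl(oxo)-λ6-sulfanylidene]ethan-1-one | COc1ccc(C(=O)C=S(C)(C)=O)cc1OCc1ccccc1
A4 | alternative 2 | 3'-benzyloxy-5-hydroxy-6,7,8,4'-tetramethoxyflavone | COc1ccc(-c2cc(=O)c3c(O)c(OC)c(OC)c(OC)c3o2)cc1OCc1ccccc1
A5 | alternative 2 | 3'-benzyloxy-6,8-dibromo-5-hydroxy-7,4'-dimethoxyflavone | COc1ccc(-c2cc(=O)c3c(O)c(Br)c(OC)c(Br)c3o2)cc1OCc1ccccc1
A6 | alternative 2 | 5,7,3'-trihydroxy-4'-methoxyflavone (diosmetin) | COc1ccc(-c2cc(=O)c3c(O)cc(O)cc3o2)cc1O
A7 | alternative 3 | 6,3'-bis(benzyloxy)-5-(tert-butyldimethylsilyloxy)-4'-methoxy-7,8-(carbonyldioxy)flavone | COc1ccc(-c2cc(=O)c3c(O[Si](C)(C)C(C)(C)C)c(OCc4ccccc4)c4OC(=O)Oc4c3o2)cc1OCc1ccccc1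
A8 | alternative 3 | 6-[3-(benzyloxy)-4-methoxyphenyl]-3-[(Z)-2-(benzyloxy)-1-(tert-butyldimethylsilyloxy)ethenyl]-4H-pyran-4-one | COc1ccc(-c2cc(=O)c(/C(O[Si](C)(C)C(C)(C)C)=C/OCc3ccccc3)co2)cc1OCc1ccccc1
A9 | alternative 3 | 4,5-dichloro-1,3-dioxol-2-one (dichlorovinylene carbonate) | O=C1OC(Cl)=C(Cl)O1
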